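**Retrosynthetic overview**

- The strategy rests on the single bond that holds the two davidigenin units together: C3 of the 4-hydroxyphenyl ring B of one half to C5' of the 2,4-dihydroxybenzoyl ring C of the other, each carbon lying next to a phenol oxygen (O4 on ring B, O4' on ring C).
- A di-tert-butylsilylene bridge between O4 and O4' turns this biaryl coupling into a seven-membered ring closure: palladium-catalysed C–H arylation from a C5' bromide onto C3–H. Fluoride then excises the bridge and hydrogenolysis removes four benzyl ethers.
- The bis(aryloxy)silane is assembled from tBu2Si(OTf)2 and two complete dihydrochalcone monomers, one with only the ring B phenol free, the other with a C5' bromine and only the 4'-OH free.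
- Each monomer comes from a Claisen–Schmidt condensation of a protected acetophenone (rings A and C) with a 4-oxygenated benzaldehyde (rings B and D), followed by RhCl(PPh3)3-catalysed saturation of the enone.
- Ring order: all four benzene rings are purchased; the only ring made is the temporary dioxasilepine, closed in step 10 and opened again in step 11.

Key step: step 10

Remark: rings A/B are the benzoyl and phenethyl rings of the half joined through C3, rings C/D those of the half joined through C5'; the target has no stereocentre and its biaryl axis, flanked by only two ortho hydroxyls, rotates freely, so no step has to control configuration; 5-bromo-2,4-dihydroxyacetophenone and tBu2Si(OTf)2 are taken as purchased.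

**Route**

Step 1
Reactants: 1 2,4-dihydroxyacetophenone (ring A)
Product: 2 2,4-bis(benzyloxy)acetophenone
Conditions: BnBr (2.5 equiv), K2CO3 (3 equiv), DMF, 70 °C
Reagents that add atoms: benzyl bromide, BrCc1ccccc1
Why: Williamson etherification of both phenols, the dipolar solvent and heat being enough to alkylate the hydrogen-bonded 2-OH as well as the free 4-OH.

Step 2
Reactants: 2 2,4-bis(benzyloxy)acetophenone; 3 4-hydroxybenzaldehyde (ring B)
Product: 4 (E)-1-[2,4-bis(benzyloxy)phenyl]-3-(4-hydroxyphenyl)prop-2-en-1-one
Conditions: KOH (50% aq., 10 equiv), EtOH, rt → 40 °C; then aq. HCl to pH 4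
Reagents that add atoms: none
Why: Claisen–Schmidt condensation in which the methyl ketone is the only enolisable partner and the aldehyde, although slowed as its phenoxide, the only electrophile; dehydration under equilibrating conditions should give the E enone, whose geometry is erased in the next step.

Step 3
Reactants: 4 (E)-1-[2,4-bis(benzyloxy)phenyl]-3-(4-hydroxyphenyl)prop-2-en-1-one
Product: 5 1-[2,4-bis(benzyloxy)phenyl]-3-(4-hydroxyphenyl)propan-1-one (monomer 1, ring B phenol free)
Conditions: RhCl(PPh3)3 (5 mol %), H2 (1–3 atm), toluene/EtOH (1:1), 50 °C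
Reagents that add atoms: none
Why: homogeneous rhodium-catalysed hydrogenation saturates only the conjugated C=C and, unlike heterogeneous palladium, should leave the aryl ketone and both benzyl ethers intact.

Step 4
Reactants: 6 5-bromo-2,4-dihydroxyacetophenone (ring C)
Product: 7 5-bromo-2-hydroxy-4-(methoxymethoxy)acetophenone
Conditions: MOMCl (1.1 equiv), K2CO3, acetone, 0 °C → rt
Reagents that add atoms: chloromethyl methyl ether, COCCl
Why: selective O-alkylation, since the 4-OH is the more acidic and accessible phenol whereas the 2-OH is held in a hydrogen bond to the acetyl carbonyl and should stay free under this mild base.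

Step 5
Reactants: 7 5-bromo-2-hydroxy-4-(methoxymethoxy)acetophenone
Product: 8 2-benzyloxy-5-bromo-4-(methoxymethoxy)acetophenone
Conditions: BnBr (1.3 equiv), K2CO3, DMF, 65 °C
Reagents that add atoms: benzyl bromide, BrCc1ccccc1
Why: Williamson etherification of the remaining chelated phenol, which needs DMF and heat, while the methoxymethyl acetal and the aryl bromide are inert to carbonate.

Step 6
Reactants: 8 2-benzyloxy-5-bromo-4-(methoxymethoxy)acetophenone; 9 4-benzyloxybenzaldehyde (ring D)
Product: 10 (E)-1-[2-benzyloxy-5-bromo-4-(methoxymethoxy)phenyl]-3-(4-benzyloxyphenyl)prop-2-en-1-one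
Conditions: KOH (50% aq., 3 equiv), EtOH/THF, rt
Reagents that add atoms: none
Why: Claisen–Schmidt condensation between the only enolisable ketone and a non-enolisable aldehyde; the acetal, the benzyl ethers and the aryl bromide tolerate hydroxide at room temperature and the E enone forms under thermodynamic control.

Step 7
Reactants: 10 (E)-1-[2-benzyloxy-5-bromo-4-(methoxymethoxy)phenyl]-3-(4-benzyloxyphenyl)prop-2-en-1-one
Product: 11 1-[2-benzyloxy-5-bromo-4-(methoxymethoxy)phenyl]-3-(4-benzyloxyphenyl)propan-1-one
Conditions: RhCl(PPh3)3 (5 mol %), H2 (1–3 atm), toluene/EtOH (1:1), 50 °C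
Reagents that add atoms: none
Why: homogeneous rhodium-catalysed hydrogenation reduces only the enone C=C and, in contrast to Pd/C, should neither insert into the aryl C–Br bond nor hydrogenolyse the benzyl ethers.

Step 8
Reactants: 11 1-[2-benzyloxy-5-bromo-4-(methoxymethoxy)phenyl]-3-(4-benzyloxyphenyl)propan-1-one
Product: 12 1-(2-benzyloxy-5-bromo-4-hydroxyphenyl)-3-(4-benzyloxyphenyl)propan-1-one (monomer 2, 4'-OH free)
Conditions: conc. HCl (cat.), MeOH/THF, 45 °C
Reagents that add atoms: none
Why: acid-catalysed transacetalisation of the methoxymethyl ether to methanol frees O4' as the only phenol, while benzyl ethers, the aryl bromide and the saturated ketone are stable to dilute HCl.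

Step 9
Reactants: 12 1-(2-benzyloxy-5-bromo-4-hydroxyphenyl)-3-(4-benzyloxyphenyl)propan-1-one; 13 di-tert-butylsilyl bis(trifluoromethanesulfonate); 5 1-[2,4-bis(benzyloxy)phenyl]-3-(4-hydroxyphenyl)propan-1-one
Product: 15 unsymmetrical bis(aryloxy)di-tert-butylsilane (O4' of ring C–Si–O4 of ring B), via aryloxysilyl triflate 14 (not isolated)
Conditions: 12, 13 (1.05 equiv), 2,6-lutidine (1.5 equiv), CH2Cl2, −78 → 0 °C; then 5 (1.1 equiv), imidazole (3 equiv), DMF, 0 → 40 °C
Reagents that add atoms: none
Why: two successive nucleophilic substitutions at silicon, in which the first triflate of 13 is displaced quickly at low temperature even by the hindered, weakly nucleophilic ortho-bromophenol, the resulting monotriflate 14 is too crowded and too weakly electrophilic to take a second molecule of 12, and it is then captured by the unhindered phenol 5 under imidazole activation, the ketones not being enolised by 2,6-lutidine at these temperatures.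

Step 10
Reactants: 15 unsymmetrical bis(aryloxy)di-tert-butylsilane
Product: 16 6,6-di-tert-butyldibenzo[d,f][1,3,2]dioxasilepine carrying both benzyl-protected dihydrochalcone chains
Conditions: Pd(OAc)2 (10 mol %), PCy3·HBF4 (20 mol %), K2CO3 (2 equiv, dried), PivOH (30 mol %), DMA, 120 °C, Ar
Reagents that add atoms: none
Why: Zerovalent palladium generated from Pd(OAc)2 and PCy3 inserts into the C5'–Br bond of ring C, and the O4'–Si–O4 bridge then holds the divalent arylpalladium pivalate over C3–H of ring B, which is broken by concerted metalation–deprotonation to an eight-membered diarylpalladacycle. Reductive elimination forges the C3–C5' bond and thereby closes the seven-membered ring Si–O4–C4–C3–C5'–C4'–O4' by C(sp2)–C(sp2) bond formation, returning zerovalent palladium. The closest known reaction type is the palladium-catalysed intramolecular direct arylation of ortho-bromoaryl aryl di-tert-butylsilylene bis-ethers to dibenzodioxasilepines. No stereocentre is created. The step needs site selectivity on both rings and cross-coupling rather than homocoupling: the bromine fixes C5' on ring C, the tether reaches only the two equivalent carbons ortho to O4 on the para-disubstituted ring B, and the intramolecular course joins exactly one molecule of each monomer. All other phenols are benzylated and the ketone α-methylenes lie too far from palladium to be arylated under carbonate.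

Step 11
Reactants: 16 6,6-di-tert-butyldibenzo[d,f][1,3,2]dioxasilepine carrying both chains
Product: 17 tetra-O-benzyl biphenol (free OH at O4 of ring B and O4' of ring C)
Conditions: Bu4NF (2.5 equiv), AcOH (2.5 equiv), THF, 0 °C → rt
Reagents that add atoms: none
Why: fluoride-mediated desilylation driven by the strength of the Si–F bond expels both aryloxides, acetic acid protonating them so that the ketones see no strong base, and benzyl ethers are untouched.

Step 12
Reactants: 17 tetra-O-benzyl biphenol
Product: 18 target CID44566750
Conditions: H2 (1 atm), 10% Pd/C, EtOAc, rt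
Reagents that add atoms: none
Why: palladium-catalysed hydrogenolysis of the four benzylic C–O bonds; the two aryl ketones, deactivated by ortho and para oxygen donors, should survive at ambient pressure in a neutral solvent if the reaction is stopped once hydrogen uptake ceases.

**Compound list**

1 | 2,4-dihydroxyacetophenone | CC(=O)c1ccc(O)cc1O | starting material
2 | 2,4-bis(benzyloxy)acetophenone | CC(=O)c1ccc(OCc2ccccc2)cc1OCc1ccccc1 | intermediate
3 | 4-hydroxybenzaldehyde | O=Cc1ccc(O)cc1 | starting material
4 | (E)-1-[2,4-bis(benzyloxy)phenyl]-3-(4-hydroxyphenyl)prop-2-en-1-one | O=C(/C=C/c1ccc(O)cc1)c1ccc(OCc2ccccc2)cc1OCc1ccccc1 | intermediate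
5 | 1-[2,4-bis(benzyloxy)phenyl]-3-(4-hydroxyphenyl)propan-1-one (monomer 1) | O=C(CCc1ccc(O)cc1)c1ccc(OCc2ccccc2)cc1OCc1ccccc1 | intermediate
6 | 5-bromo-2,4-dihydroxyacetophenone | CC(=O)c1cc(Br)c(O)cc1O | starting material
7 | 5-bromo-2-hydroxy-4-(methoxymethoxy)acetophenone | CC(=O)c1cc(Br)c(OCOC)cc1O | intermediate
8 | 2-benzyloxy-5-bromo-4-(methoxymethoxy)acetophenone | CC(=O)c1cc(Br)c(OCOC)cc1OCc1ccccc1 | intermediate
9 | 4-benzyloxybenzaldehyde | O=Cc1ccc(OCc2ccccc2)cc1 | starting material
10 | (E)-1-[2-benzyloxy-5-bromo-4-(methoxymethoxy)phenyl]-3-(4-benzyloxyphenyl)prop-2-en-1-one | O=C(/C=C/c1ccc(OCc2ccccc2)cc1)c1cc(Br)c(OCOC)cc1OCc1ccccc1 | intermediate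
11 | 1-[2-benzyloxy-5-bromo-4-(methoxymethoxy)phenyl]-3-(4-benzyloxyphenyl)propan-1-one | O=C(CCc1ccc(OCc2ccccc2)cc1)c1cc(Br)c(OCOC)cc1OCc1ccccc1 | intermediate
12 | 1-(2-benzyloxy-5-bromo-4-hydroxyphenyl)-3-(4-benzyloxyphenyl)propan-1-one (monomer 2) | O=C(CCc1ccc(OCc2ccccc2)cc1)c1cc(Br)c(O)cc1OCc1ccccc1 | intermediate
13 | di-tert-butylsilyl bis(trifluoromethanesulfonate) | CC(C)(C)[Si](OS(=O)(=O)C(F)(F)F)(OS(=O)(=O)C(F)(F)F)C(C)(C)C | starting material
14 | di-tert-butyl(aryloxy)silyl trifluoromethanesulfonate derived from 12 through O4' of ring C | CC(C)(C)[Si](OS(=O)(=O)C(F)(F)F)(Oc1cc(OCc2ccccc2)c(C(=O)CCc2ccc(OCc3ccccc3)cc2)cc1Br)C(C)(C)C | intermediate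
15 | di-tert-butylsilane bearing the aryloxy group of 12 (O4' of ring C) and the aryloxy group of 5 (O4 of ring B) | CC(C)(C)[Si](Oc1ccc(CCC(=O)c2ccc(OCc3ccccc3)cc2OCc2ccccc2)cc1)(Oc1cc(OCc2ccccc2)c(C(=O)CCc2ccc(OCc3ccccc3)cc2)cc1Br)C(C)(C)C | intermediate
16 | 6,6-di-tert-butyldibenzo[d,f][1,3,2]dioxasilepine carrying both benzyl-protected dihydrochalcone chains | CC(C)(C)[Si]1(C(C)(C)C)Oc2ccc(CCC(=O)c3ccc(OCc4ccccc4)cc3OCc3ccccc3)cc2-c2cc(C(=O)CCc3ccc(OCc4ccccc4)cc3)c(OCc3ccccc3)cc2O1 | intermediate
17 | tetra-O-benzyl biphenol (2,2'-dihydroxybiaryl, all other phenols benzylated) | O=C(CCc1ccc(O)c(-c2cc(C(=O)CCc3ccc(OCc4ccccc4)cc3)c(OCc3ccccc3)cc2O)c1)c1ccc(OCc2ccccc2)cc1OCc1ccccc1 | intermediate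
18 | CID44566750 | O=C(CCc1ccc(O)c(-c2cc(C(=O)CCc3ccc(O)cc3)c(O)cc2O)c1)c1ccc(O)cc1O | target

**Step count and risks**

Total step count: 12 (compound 14 is not isolated). Longest linear sequence: 9 steps (6 to 18, steps 4 to 12); the branch from 1 takes 7 steps (steps 1 to 3 and 9 to 12).

Steps most likely to fail:

1. Step 10. The arylpalladium intermediate may be reduced (loss of bromine without C–C bond formation), the silicon bridge may be lost from the acidic para-acylphenol oxygen under carbonate at 120 °C before the palladacycle forms, or a tert-butyl C–H may be metalated in place of C3–H. The fallback forms the same biaryl bond by intermolecular cross-coupling; it sets out from 11 and 5 and returns to the route at 17. Bromide 11 would undergo Miyaura borylation (B2pin2, PdCl2(dppf), KOAc, dioxane, 90 °C) to the pinacol boronate F1. Monomer 5 would be iodinated ortho to its free phenol (N-iodosuccinimide, catalytic p-TsOH, MeCN, 0 °C) to the 3-iodo-4-hydroxy dihydrochalcone F2. Suzuki–Miyaura coupling of F1 with F2 (PdCl2(dppf), K2CO3, dioxane/water, 80 °C) should give the mono-methoxymethyl biaryl F3, and HCl in MeOH would then free O4' to reach 17, bypassing 15 and 16.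

2. Step 9. Aryloxy groups may exchange at silicon and give the two symmetrical bis-ethers, the second displacement may stall at the crowded silicon, or the monotriflate may be hydrolysed by adventitious water. The fallback separates the two Si–O bond formations through an isolable hydrosilane; it sets out from 12 and returns at 15. Phenol 12 would be silylated with di-tert-butylchlorosilane (imidazole, DMF, rt) to the aryloxy(di-tert-butyl)hydrosilane F4, whose Si–H bond cannot take a second phenol and which can be purified. N-Bromosuccinimide (CH2Cl2, 0 °C) would then convert Si–H into the aryloxysilyl bromide F5, which is treated in the same flask with 5, imidazole and DMF to give 15.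

3. Step 2. The aldehyde reacts as its phenoxide, a vinylogous carboxylate, so the aldol addition may stall or revert and conversion may stay low. The fallback masks the phenol during the condensation; it sets out from 3 and returns at 4. Aldehyde 3 would be converted (MOMCl, K2CO3, acetone) into 4-(methoxymethoxy)benzaldehyde F6. Claisen–Schmidt condensation with 2 (KOH, EtOH, rt) should give the methoxymethyl-protected chalcone F7, and HCl in MeOH at 45 °C would release 4.

Further compounds
F1 | step 10 | 1-[2-benzyloxy-4-(methoxymethoxy)-5-(4,4,5,5-tetramethyl-1,3,2-dioxaborolan-2-yl)phenyl]-3-(4-benzyloxyphenyl)propan-1-one | O=C(CCc1ccc(OCc2ccccc2)cc1)c1cc(B2OC(C)(C)C(C)(C)O2)c(OCOC)cc1OCc1ccccc1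
F2 | step 10 | 1-[2,4-bis(benzyloxy)phenyl]-3-(4-hydroxy-3-iodophenyl)propan-1-one | O=C(CCc1ccc(O)c(I)c1)c1ccc(OCc2ccccc2)cc1OCc1ccccc1
F3 | step 10 | tetra-O-benzyl biaryl with O4' of ring C as methoxymethyl ether and O4 of ring B free | O=C(CCc1ccc(O)c(-c2cc(C(=O)CCc3ccc(OCc4ccccc4)cc3)c(OCc3ccccc3)cc2OCOC)c1)c1ccc(OCc2ccccc2)cc1OCc1ccccc1
F4 | step 9 | aryloxy(di-tert-butyl)hydrosilane derived from 12 | CC(C)(C)[SiH](Oc1cc(OCc2ccccc2)c(C(=O)CCc2ccc(OCc3ccccc3)cc2)cc1Br)C(C)(C)C
F5 | step 9 | aryloxy(di-tert-butyl)silyl bromide derived from F4 | CC(C)(C)[Si](Br)(Oc1cc(OCc2ccccc2)c(C(=O)CCc2ccc(OCc3ccccc3)cc2)cc1Br)C(C)(C)C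
F6 | step 2 | 4-(methoxymethoxy)benzaldehyde | COCOc1ccc(C=O)cc1
F7 | step 2 | (E)-1-[2,4-bis(benzyloxy)phenyl]-3-[4-(methoxymethoxy)phenyl]prop-2-en-1-one | O=C(/C=C/c1ccc(OCOC)cc1)c1ccc(OCc2ccccc2)cc1OCc1ccccc1
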